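**Retrosynthetic overview**

1. Feature: ring A (C4a, C5–C8, C8a) is a phloroglucinol ring whose oxygens at C5, C7 and C8a alternate with the acyl carbon C4a, the hydrogen at C6 and the branched alkyl chain at C8. The route builds this ring from acyclic pieces so that only O8a arrives free, and ring C can then close only to the 8-alkyl (not the 6-alkyl) isomer.
2. Ring A (first): photochemical benzannulation of diazoketone 5 with siloxyalkyne 19 forms C8–C8a, C6–C7 and C4a–C8a and gives phenol 23. O5 and O7 are both carried as triisopropylsilyl ethers, the first coming from the silyl enol ether of butane-2,3-dione.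
3. Ring C (second): O-to-C acetyl shift to C4a, enaminone formation, closure through O8a to chromone 27.
4. Ring B (attached last): the C2–aryl bond and the C2 stereocentre by rhodium-catalysed asymmetric 1,4-addition of boronic acid 32 to 27, then one global desilylation.
5. Side chain: the methyl-bearing centre comes from (S)-3-bromo-2-methylpropan-1-ol, the prenyl-bearing centre from an Evans alkylation, the alkyne from acetylide displacement, and the ynol silyl ether from oxidation of the lithium acetylide.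

Key step: step 11

Assumption: in step 17 the (S) antipode of MeO-F12-BIPHEP (2,2'-bis[bis(3,4,5-trifluorophenyl)phosphino]-6,6'-dimethoxy-1,1'-biphenyl) is taken to deliver the aryl group to the Re face of C2, by analogy with (S)-biaryl diphosphine–rhodium additions to cyclohex-2-enone. If a model run on 5,7-dimethoxychromone shows the opposite sense, the (R) ligand is used with no other change.

**Route**

Step 1
Reactants: 1 butane-2,3-dione
Product: 2 3-[(triisopropylsilyl)oxy]but-3-en-2-one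
Conditions: TIPSOTf (1.0 equiv), Et3N, CH2Cl2, 0 °C
Reagents that add atoms: triisopropylsilyl trifluoromethanesulfonate, CC(C)[Si](C(C)C)(C(C)C)OS(=O)(=O)C(F)(F)F
Why: Soft enolisation of the alpha-diketone by silyl triflate and amine (O-silylation of an enolisable ketone) should give the mono silyl enol ether, one equivalent of triflate leaving the second carbonyl untouched, and the bulky silyl group is chosen because it must survive as the C5 aryl ether to the last step.

Step 2
Reactants: 2 3-[(triisopropylsilyl)oxy]but-3-en-2-one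
Product: 5 1-diazo-3-[(triisopropylsilyl)oxy]but-3-en-2-one, via lithium dienolate 3 (not isolated), via trifluoroacetyl diketone 4 (not isolated)
Conditions: LiN(SiMe3)2, THF, −78 °C; CF3CO2CH2CF3, −78 °C; cold 1 M HCl work-up; then MsN3, Et3N, H2O (1 equiv), MeCN, rt
Reagents that add atoms: methanesulfonyl azide, CS(=O)(=O)N=[N+]=[N-]
Why: Detrifluoroacetylative diazo transfer (Claisen trifluoroacetylation of the kinetic methyl-ketone enolate, then Regitz diazo transfer with loss of the trifluoroacetyl group as its sulfonamide) is the standard entry to alpha,beta-unsaturated diazomethyl ketones and avoids diazomethane, which would add to the enone.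

Step 3
Reactants: 6 (S)-3-bromo-2-methylpropan-1-ol
Product: 7 (S)-(3-bromo-2-methylpropoxy)(tert-butyl)dimethylsilane
Conditions: TBSCl, imidazole, CH2Cl2, 0 °C → rt
Reagents that add atoms: tert-butyldimethylsilyl chloride, CC(C)(C)[Si](C)(C)Cl
Why: Standard silylation of a primary alcohol, which leaves the bromide and the stereocentre untouched.

Step 4
Reactants: 7 (S)-(3-bromo-2-methylpropoxy)(tert-butyl)dimethylsilane
Product: 9 (R)-4-[(tert-butyldimethylsilyl)oxy]-3-methylbutanoic acid, via Grignard reagent 8 (not isolated)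
Conditions: Mg turnings (BrCH2CH2Br activation), THF, 45 °C; CO2 (dry gas), −40 → 0 °C; cold 1 M HCl to pH 3
Reagents that add atoms: carbon dioxide, O=C=O
Why: Grignard formation from the primary bromide and carboxylation adds the carboxyl carbon; the stereocentre is beta to magnesium and cannot epimerise (its descriptor changes only through priorities), and the silyl ether is too far from the metal to be eliminated.

Step 5
Reactants: 9 (R)-4-[(tert-butyldimethylsilyl)oxy]-3-methylbutanoic acid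
Product: 11 (S)-4-benzyl-3-{(R)-4-[(tert-butyldimethylsilyl)oxy]-3-methylbutanoyl}oxazolidin-2-one, via mixed pivalic anhydride 10 (not isolated)
Conditions: PivCl, Et3N, THF, −20 °C; then (S)-4-benzyloxazolidin-2-one, LiCl, −20 °C → rt
Reagents that add atoms: (S)-4-benzyloxazolidin-2-one, O=C1OC[C@H](Cc2ccccc2)N1
Why: N-Acylation of the oxazolidinone through the mixed pivalic anhydride with LiCl/Et3N activation is the usual one-flask way to Evans imides and does not touch the beta-stereocentre.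

Step 6
Reactants: 11 (S)-4-benzyl-3-{(R)-4-[(tert-butyldimethylsilyl)oxy]-3-methylbutanoyl}oxazolidin-2-one
Product: 13 (S)-4-benzyl-3-{(2S,3R)-4-[(tert-butyldimethylsilyl)oxy]-3-methyl-2-(3-methylbut-2-en-1-yl)butanoyl}oxazolidin-2-one, via sodium Z-enolate 12 (not isolated)
Conditions: NaN(SiMe3)2, THF, −78 °C; 1-bromo-3-methylbut-2-ene, −78 → −45 °C
Reagents that add atoms: 1-bromo-3-methylbut-2-ene (prenyl bromide), CC(C)=CCBr
Why: Evans asymmetric alkylation, in which the chelated sodium Z-enolate is alkylated by the reactive allylic bromide on the face anti to the benzyl group, so the auxiliary sets the new centre (2S in 13, the later prenyl-bearing side-chain carbon of R configuration) whatever the bias of the neighbouring methyl-bearing centre.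

Step 7
Reactants: 13 (S)-4-benzyl-3-{(2S,3R)-4-[(tert-butyldimethylsilyl)oxy]-3-methyl-2-(3-methylbut-2-en-1-yl)butanoyl}oxazolidin-2-one
Product: 14 (2S,3R)-4-[(tert-butyldimethylsilyl)oxy]-3-methyl-2-(3-methylbut-2-en-1-yl)butan-1-ol
Conditions: LiBH4, MeOH (2 equiv), Et2O, 0 °C
Reagents that add atoms: none
Why: Reductive cleavage of the imide by hydride attack at the exocyclic carbonyl (LiBH4/MeOH) should release the primary alcohol and the auxiliary without epimerisation, the small alkoxyborohydride coping with the alpha-branched acyl group.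

Step 8
Reactants: 14 (2S,3R)-4-[(tert-butyldimethylsilyl)oxy]-3-methyl-2-(3-methylbut-2-en-1-yl)butan-1-ol
Product: 15 (2S,3R)-4-[(tert-butyldimethylsilyl)oxy]-3-methyl-2-(3-methylbut-2-en-1-yl)butyl 4-methylbenzenesulfonate
Conditions: TsCl, Et3N, DMAP (cat.), CH2Cl2, 0 °C → rt
Reagents that add atoms: 4-methylbenzenesulfonyl chloride, Cc1ccc(cc1)S(Cl)(=O)=O
Why: Sulfonylation of the primary alcohol provides the leaving group for chain extension.

Step 9
Reactants: 15 (2S,3R)-4-[(tert-butyldimethylsilyl)oxy]-3-methyl-2-(3-methylbut-2-en-1-yl)butyl 4-methylbenzenesulfonate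
Product: 16 tert-butyl{[(2R,3R)-2,6-dimethyl-3-(prop-2-yn-1-yl)hept-5-en-1-yl]oxy}dimethylsilane
Conditions: LiC≡CH·H2NCH2CH2NH2 (3 equiv), DMSO, 15 °C → rt
Reagents that add atoms: lithium acetylide–ethane-1,2-diamine complex, [Li]C#C.NCCN
Why: SN2 displacement of a primary tosylate by lithium acetylide in DMSO is routine for beta-branched substrates, places the side-chain methylene next to the alkyne and touches neither stereocentre.

Step 10
Reactants: 16 tert-butyl{[(2R,3R)-2,6-dimethyl-3-(prop-2-yn-1-yl)hept-5-en-1-yl]oxy}dimethylsilane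
Product: 19 tert-butyl{[(2R,3R)-2,6-dimethyl-3-{3-[(triisopropylsilyl)oxy]prop-2-yn-1-yl}hept-5-en-1-yl]oxy}dimethylsilane, via lithium acetylide 17 (not isolated), via lithium ynolate 18 (not isolated)
Conditions: n-BuLi, THF, −78 °C; t-BuOOLi (from t-BuOOH and LiN(SiMe3)2, THF, −78 °C), −78 → 0 °C; TIPSOTf, −78 °C → rt; NaHCO3 work-up, Et3N-deactivated silica
Reagents that add atoms: tert-butyl hydroperoxide (used as its lithium salt), CC(C)(C)OO; triisopropylsilyl trifluoromethanesulfonate, CC(C)[Si](C(C)C)(C(C)C)OS(=O)(=O)C(F)(F)F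
Why: The acetylide carbon attacks the peroxide oxygen of t-BuOOLi with loss of tert-butoxide (electrophilic oxygenation of an acetylide to a lithium ynolate) and the ynolate is silylated on oxygen by the bulky triflate, the established route from terminal alkynes to 1-silyloxyalkynes.

Step 11
Reactants: 5 1-diazo-3-[(triisopropylsilyl)oxy]but-3-en-2-one; 19 tert-butyl{[(2R,3R)-2,6-dimethyl-3-{3-[(triisopropylsilyl)oxy]prop-2-yn-1-yl}hept-5-en-1-yl]oxy}dimethylsilane
Product: 23 2-[(2R,3R)-4-[(tert-butyldimethylsilyl)oxy]-3-methyl-2-(3-methylbut-2-en-1-yl)butyl]-3,5-bis[(triisopropylsilyl)oxy]phenol, via vinylketene 20 (not isolated), via vinylcyclobutenone 21 (not isolated), via dienylketene 22 (not isolated)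
Conditions: hν (254 nm, low-pressure Hg lamp, quartz), ClCH2CH2Cl (0.2 M), rt, 19 (1 equiv), 5 (2 equiv in two portions); then 80 °C in the dark
Reagents that add atoms: none
Why: Light expels N2 from 5 and the 1-silyloxyvinyl group shifts to the carbene carbon (photochemical Wolff rearrangement) to give vinylketene 20, whose ketene carbonyl carbon and alpha-carbon add across the ynol ether in a [2+2] cycloaddition to give 4-vinylcyclobutenone 21, which opens by four-electron electrocyclic cleavage of its C(=O)–C(sp3) bond (on irradiation or at 80 °C) to dienylketene 22. Ring A is closed by six-electron electrocyclisation of 22, the ketene carbon bonding to the terminal methylene (the C4a–C8a bond), and the resulting cyclohexa-2,4-dienone tautomerises to phenol 23; C8–C8a and C6–C7 come from the [2+2] step. The closest known reaction type is the Danheiser benzannulation of alpha-diazo ketones with siloxyalkynes. No stereocentre is formed in 23, since the sp3 carbon of 21 is lost on ring opening and the two side-chain centres are remote from every reacting atom. The selectivity needed is the regiochemistry of the ketene–alkyne addition, and it is secured by the oxygen-polarised alkyne, whose nucleophilic alkyl-bearing carbon attacks the ketene carbonyl carbon, so that the oxygens arrive as free OH at C8a and as silyl ethers at C7 and C5. The six-electron closure of 22 should far outrun any ketene addition to the prenyl alkene three atoms away, and the excess of 5 makes up for ketene lost to dimerisation.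

Step 12
Reactants: 23 2-[(2R,3R)-4-[(tert-butyldimethylsilyl)oxy]-3-methyl-2-(3-methylbut-2-en-1-yl)butyl]-3,5-bis[(triisopropylsilyl)oxy]phenol
Product: 24 2-[(2R,3R)-4-[(tert-butyldimethylsilyl)oxy]-3-methyl-2-(3-methylbut-2-en-1-yl)butyl]-3,5-bis[(triisopropylsilyl)oxy]phenyl acetate
Conditions: Ac2O, Et3N, DMAP (cat.), CH2Cl2, rt
Reagents that add atoms: acetic anhydride, CC(=O)OC(C)=O
Why: DMAP-catalysed O-acetylation of the only free hydroxyl, the hindered C8a phenol.

Step 13
Reactants: 24 2-[(2R,3R)-4-[(tert-butyldimethylsilyl)oxy]-3-methyl-2-(3-methylbut-2-en-1-yl)butyl]-3,5-bis[(triisopropylsilyl)oxy]phenyl acetate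
Product: 25 1-{2-hydroxy-3-[(2R,3R)-4-[(tert-butyldimethylsilyl)oxy]-3-methyl-2-(3-methylbut-2-en-1-yl)butyl]-4,6-bis[(triisopropylsilyl)oxy]phenyl}ethan-1-one
Conditions: hν (254 nm, quartz), degassed cyclohexane (0.01 M), rt
Reagents that add atoms: none
Why: Photo-Fries rearrangement, in which excitation cleaves the ArO–acyl bond and the caged acetyl radical recombines at the only free ortho carbon (C4a), the para carbon C6 being screened by two flanking triisopropylsilyloxy groups, under neutral conditions that spare the silyl ethers and the trisubstituted alkene where a Lewis-acid Fries rearrangement would not.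

Step 14
Reactants: 25 1-{2-hydroxy-3-[(2R,3R)-4-[(tert-butyldimethylsilyl)oxy]-3-methyl-2-(3-methylbut-2-en-1-yl)butyl]-4,6-bis[(triisopropylsilyl)oxy]phenyl}ethan-1-one
Product: 27 8-[(2R,3R)-4-[(tert-butyldimethylsilyl)oxy]-3-methyl-2-(3-methylbut-2-en-1-yl)butyl]-5,7-bis[(triisopropylsilyl)oxy]-4H-chromen-4-one, via enaminone 26 (not isolated)
Conditions: Me2NCH(OMe)2, toluene, 85 °C; concentrate; then AcOH (5 equiv), toluene, 60 °C
Reagents that add atoms: N,N-dimethylformamide dimethyl acetal, COC(OC)N(C)C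
Why: Condensation of the methyl ketone with the amide acetal gives the enaminone, and acid-promoted conjugate addition of the C8a hydroxyl with loss of dimethylamine (6-endo addition–elimination) closes ring C; as O5 and O7 are silylated only O8a can cyclise, which fixes the alkyl group at C8.

Step 15
Reactants: 28 4-bromo-3-methoxyphenol
Product: 29 (4-bromo-3-methoxyphenoxy)triisopropylsilane
Conditions: TIPSCl, imidazole, DMF, rt
Reagents that add atoms: triisopropylsilyl chloride, CC(C)[Si](Cl)(C(C)C)C(C)C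
Why: Standard silylation of a phenol, giving an aryl silyl ether that tolerates the organolithium step and is removed together with the others at the end.

Step 16
Reactants: 29 (4-bromo-3-methoxyphenoxy)triisopropylsilane
Product: 32 {2-methoxy-4-[(triisopropylsilyl)oxy]phenyl}boronic acid, via aryllithium 30 (not isolated), via lithium arylborate 31 (not isolated)
Conditions: n-BuLi, THF, −78 °C; B(OiPr)3, −78 °C → rt; aq NH4Cl then 1 M HCl to pH 5
Reagents that add atoms: triisopropyl borate, CC(C)OB(OC(C)C)OC(C)C; water, O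
Why: Bromine–lithium exchange, trapping of the aryllithium with the borate ester and mild hydrolysis give the boronic acid, the para silyl ether being inert to n-BuLi at −78 °C.

Step 17
Reactants: 27 8-[(2R,3R)-4-[(tert-butyldimethylsilyl)oxy]-3-methyl-2-(3-methylbut-2-en-1-yl)butyl]-5,7-bis[(triisopropylsilyl)oxy]-4H-chromen-4-one; 32 {2-methoxy-4-[(triisopropylsilyl)oxy]phenyl}boronic acid
Product: 33 (2S)-8-[(2R,3R)-4-[(tert-butyldimethylsilyl)oxy]-3-methyl-2-(3-methylbut-2-en-1-yl)butyl]-2-{2-methoxy-4-[(triisopropylsilyl)oxy]phenyl}-5,7-bis[(triisopropylsilyl)oxy]-2,3-dihydro-4H-chromen-4-one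
Conditions: [Rh(OH){(S)-MeO-F12-BIPHEP}]2 (2.5 mol %), 32 (3 equiv, in portions), toluene/H2O (10:1), 40 °C
Reagents that add atoms: none
Why: Rhodium-catalysed asymmetric 1,4-addition of an arylboronic acid to a chromone (Hayashi–Miyaura reaction), in which transmetalation gives an aryl–rhodium species that inserts the C2=C3 bond on the Re face of C2 under control of the (S)-diphosphine and hydrolysis of the oxa-pi-allyl rhodium sets C2 as S, the distant side-chain centres having no say and the base-free medium avoiding retro-oxa-Michael opening.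

Step 18
Reactants: 33 (2S)-8-[(2R,3R)-4-[(tert-butyldimethylsilyl)oxy]-3-methyl-2-(3-methylbut-2-en-1-yl)butyl]-2-{2-methoxy-4-[(triisopropylsilyl)oxy]phenyl}-5,7-bis[(triisopropylsilyl)oxy]-2,3-dihydro-4H-chromen-4-one
Product: 34 (2S)-5,7-dihydroxy-8-[(2R,3R)-4-hydroxy-3-methyl-2-(3-methylbut-2-en-1-yl)butyl]-2-(4-hydroxy-2-methoxyphenyl)-2,3-dihydro-4H-chromen-4-one (CNP0081318.1)
Conditions: Bu4NF (8 equiv), AcOH (8 equiv), THF, 0 °C → rt
Reagents that add atoms: none
Why: Fluoride cleaves the three aryl and the one alkyl Si–O bonds (global desilylation), and the acetic acid buffer keeps the phenols protonated so that the flavanone should neither ring-open to the chalcone nor epimerise at C2.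

**Compound list**

1 | butane-2,3-dione | CC(=O)C(C)=O | starting material
2 | 3-[(triisopropylsilyl)oxy]but-3-en-2-one | CC(=O)C(=C)O[Si](C(C)C)(C(C)C)C(C)C | intermediate
3 | lithium 3-[(triisopropylsilyl)oxy]buta-1,3-dien-2-olate | [Li]OC(=C)C(=C)O[Si](C(C)C)(C(C)C)C(C)C | intermediate
4 | 1,1,1-trifluoro-5-[(triisopropylsilyl)oxy]hex-5-ene-2,4-dione | O=C(CC(=O)C(=C)O[Si](C(C)C)(C(C)C)C(C)C)C(F)(F)F | intermediate
5 | 1-diazo-3-[(triisopropylsilyl)oxy]but-3-en-2-one | [N-]=[N+]=CC(=O)C(=C)O[Si](C(C)C)(C(C)C)C(C)C | intermediate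
6 | (S)-3-bromo-2-methylpropan-1-ol | BrC[C@@H](C)CO | starting material
7 | (S)-(3-bromo-2-methylpropoxy)(tert-butyl)dimethylsilane | BrC[C@@H](C)CO[Si](C)(C)C(C)(C)C | intermediate
8 | {(S)-3-[(tert-butyldimethylsilyl)oxy]-2-methylpropyl}magnesium bromide | Br[Mg]C[C@@H](C)CO[Si](C)(C)C(C)(C)C | intermediate
9 | (R)-4-[(tert-butyldimethylsilyl)oxy]-3-methylbutanoic acid | OC(=O)C[C@@H](C)CO[Si](C)(C)C(C)(C)C | intermediate
10 | (R)-4-[(tert-butyldimethylsilyl)oxy]-3-methylbutanoic pivalic anhydride | CC(C)(C)C(=O)OC(=O)C[C@@H](C)CO[Si](C)(C)C(C)(C)C | intermediate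
11 | (S)-4-benzyl-3-{(R)-4-[(tert-butyldimethylsilyl)oxy]-3-methylbutanoyl}oxazolidin-2-one | O=C(C[C@@H](C)CO[Si](C)(C)C(C)(C)C)N1[C@@H](Cc2ccccc2)COC1=O | intermediate
12 | sodium (1Z,3R)-1-[(S)-4-benzyl-2-oxooxazolidin-3-yl]-4-[(tert-butyldimethylsilyl)oxy]-3-methylbut-1-en-1-olate | [Na]O/C(=C\[C@@H](C)CO[Si](C)(C)C(C)(C)C)N1[C@@H](Cc2ccccc2)COC1=O | intermediate
13 | (S)-4-benzyl-3-{(2S,3R)-4-[(tert-butyldimethylsilyl)oxy]-3-methyl-2-(3-methylbut-2-en-1-yl)butanoyl}oxazolidin-2-one | O=C([C@@H](CC=C(C)C)[C@@H](C)CO[Si](C)(C)C(C)(C)C)N1[C@@H](Cc2ccccc2)COC1=O | intermediate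
14 | (2S,3R)-4-[(tert-butyldimethylsilyl)oxy]-3-methyl-2-(3-methylbut-2-en-1-yl)butan-1-ol | OC[C@@H](CC=C(C)C)[C@@H](C)CO[Si](C)(C)C(C)(C)C | intermediate
15 | (2S,3R)-4-[(tert-butyldimethylsilyl)oxy]-3-methyl-2-(3-methylbut-2-en-1-yl)butyl 4-methylbenzenesulfonate | Cc1ccc(cc1)S(=O)(=O)OC[C@@H](CC=C(C)C)[C@@H](C)CO[Si](C)(C)C(C)(C)C | intermediate
16 | tert-butyl{[(2R,3R)-2,6-dimethyl-3-(prop-2-yn-1-yl)hept-5-en-1-yl]oxy}dimethylsilane | C#CC[C@@H](CC=C(C)C)[C@@H](C)CO[Si](C)(C)C(C)(C)C | intermediate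
17 | lithium acetylide of 16 | [Li]C#CC[C@@H](CC=C(C)C)[C@@H](C)CO[Si](C)(C)C(C)(C)C | intermediate
18 | lithium ynolate, lithium (4R,5R)-6-[(tert-butyldimethylsilyl)oxy]-5-methyl-4-(3-methylbut-2-en-1-yl)hex-1-yn-1-olate | [Li]OC#CC[C@@H](CC=C(C)C)[C@@H](C)CO[Si](C)(C)C(C)(C)C | intermediate
19 | tert-butyl{[(2R,3R)-2,6-dimethyl-3-{3-[(triisopropylsilyl)oxy]prop-2-yn-1-yl}hept-5-en-1-yl]oxy}dimethylsilane | CC(C)[Si](C(C)C)(C(C)C)OC#CC[C@@H](CC=C(C)C)[C@@H](C)CO[Si](C)(C)C(C)(C)C | intermediate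
20 | 3-[(triisopropylsilyl)oxy]buta-1,3-dien-1-one (vinylketene) | O=C=CC(=C)O[Si](C(C)C)(C(C)C)C(C)C | intermediate
21 | 2-[(2R,3R)-4-[(tert-butyldimethylsilyl)oxy]-3-methyl-2-(3-methylbut-2-en-1-yl)butyl]-3-[(triisopropylsilyl)oxy]-4-{1-[(triisopropylsilyl)oxy]ethenyl}cyclobut-2-en-1-one (both epimers at the ring sp3 carbon) | O=C1C(C[C@@H](CC=C(C)C)[C@@H](C)CO[Si](C)(C)C(C)(C)C)=C(O[Si](C(C)C)(C(C)C)C(C)C)C1C(=C)O[Si](C(C)C)(C(C)C)C(C)C | intermediate
22 | 2-[(2R,3R)-4-[(tert-butyldimethylsilyl)oxy]-3-methyl-2-(3-methylbut-2-en-1-yl)butyl]-3,5-bis[(triisopropylsilyl)oxy]hexa-1,3,5-trien-1-one (dienylketene) | O=C=C(C[C@@H](CC=C(C)C)[C@@H](C)CO[Si](C)(C)C(C)(C)C)C(O[Si](C(C)C)(C(C)C)C(C)C)=CC(=C)O[Si](C(C)C)(C(C)C)C(C)C | intermediate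
23 | 2-[(2R,3R)-4-[(tert-butyldimethylsilyl)oxy]-3-methyl-2-(3-methylbut-2-en-1-yl)butyl]-3,5-bis[(triisopropylsilyl)oxy]phenol | Oc1cc(O[Si](C(C)C)(C(C)C)C(C)C)cc(O[Si](C(C)C)(C(C)C)C(C)C)c1C[C@@H](CC=C(C)C)[C@@H](C)CO[Si](C)(C)C(C)(C)C | intermediate
24 | 2-[(2R,3R)-4-[(tert-butyldimethylsilyl)oxy]-3-methyl-2-(3-methylbut-2-en-1-yl)butyl]-3,5-bis[(triisopropylsilyl)oxy]phenyl acetate | CC(=O)Oc1cc(O[Si](C(C)C)(C(C)C)C(C)C)cc(O[Si](C(C)C)(C(C)C)C(C)C)c1C[C@@H](CC=C(C)C)[C@@H](C)CO[Si](C)(C)C(C)(C)C | intermediate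
25 | 1-{2-hydroxy-3-[(2R,3R)-4-[(tert-butyldimethylsilyl)oxy]-3-methyl-2-(3-methylbut-2-en-1-yl)butyl]-4,6-bis[(triisopropylsilyl)oxy]phenyl}ethan-1-one | CC(=O)c1c(O)c(C[C@@H](CC=C(C)C)[C@@H](C)CO[Si](C)(C)C(C)(C)C)c(O[Si](C(C)C)(C(C)C)C(C)C)cc1O[Si](C(C)C)(C(C)C)C(C)C | intermediate
26 | (E)-3-(dimethylamino)-1-{2-hydroxy-3-[(2R,3R)-4-[(tert-butyldimethylsilyl)oxy]-3-methyl-2-(3-methylbut-2-en-1-yl)butyl]-4,6-bis[(triisopropylsilyl)oxy]phenyl}prop-2-en-1-one | CN(C)/C=C/C(=O)c1c(O)c(C[C@@H](CC=C(C)C)[C@@H](C)CO[Si](C)(C)C(C)(C)C)c(O[Si](C(C)C)(C(C)C)C(C)C)cc1O[Si](C(C)C)(C(C)C)C(C)C | intermediate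
27 | 8-[(2R,3R)-4-[(tert-butyldimethylsilyl)oxy]-3-methyl-2-(3-methylbut-2-en-1-yl)butyl]-5,7-bis[(triisopropylsilyl)oxy]-4H-chromen-4-one | O=c1ccoc2c(C[C@@H](CC=C(C)C)[C@@H](C)CO[Si](C)(C)C(C)(C)C)c(O[Si](C(C)C)(C(C)C)C(C)C)cc(O[Si](C(C)C)(C(C)C)C(C)C)c12 | intermediate
28 | 4-bromo-3-methoxyphenol | COc1cc(O)ccc1Br | starting material
29 | (4-bromo-3-methoxyphenoxy)triisopropylsilane | COc1cc(O[Si](C(C)C)(C(C)C)C(C)C)ccc1Br | intermediate
30 | {2-methoxy-4-[(triisopropylsilyl)oxy]phenyl}lithium | COc1cc(O[Si](C(C)C)(C(C)C)C(C)C)ccc1[Li] | intermediate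
31 | lithium triisopropoxy{2-methoxy-4-[(triisopropylsilyl)oxy]phenyl}borate | [Li+].COc1cc(O[Si](C(C)C)(C(C)C)C(C)C)ccc1[B-](OC(C)C)(OC(C)C)OC(C)C | intermediate
32 | {2-methoxy-4-[(triisopropylsilyl)oxy]phenyl}boronic acid | COc1cc(O[Si](C(C)C)(C(C)C)C(C)C)ccc1B(O)O | intermediate
33 | (2S)-8-[(2R,3R)-4-[(tert-butyldimethylsilyl)oxy]-3-methyl-2-(3-methylbut-2-en-1-yl)butyl]-2-{2-methoxy-4-[(triisopropylsilyl)oxy]phenyl}-5,7-bis[(triisopropylsilyl)oxy]-2,3-dihydro-4H-chromen-4-one | COc1cc(O[Si](C(C)C)(C(C)C)C(C)C)ccc1[C@@H]1CC(=O)c2c(O[Si](C(C)C)(C(C)C)C(C)C)cc(O[Si](C(C)C)(C(C)C)C(C)C)c(C[C@@H](CC=C(C)C)[C@@H](C)CO[Si](C)(C)C(C)(C)C)c2O1 | intermediate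
34 | (2S)-5,7-dihydroxy-8-[(2R,3R)-4-hydroxy-3-methyl-2-(3-methylbut-2-en-1-yl)butyl]-2-(4-hydroxy-2-methoxyphenyl)-2,3-dihydro-4H-chromen-4-one | COc1cc(O)ccc1[C@@H]1CC(=O)c2c(O)cc(O)c(C[C@@H](CC=C(C)C)[C@@H](C)CO)c2O1 | target

**Step count**

Total: 18 steps. Longest linear sequence: 14 steps (6 → 7 → 9 → 11 → 13 → 14 → 15 → 16 → 19 → 23 → 24 → 25 → 27 → 33 → 34, that is steps 3–14, 17 and 18).

**Steps most likely to fail, with fallbacks**

Step 11 (key benzannulation). The photogenerated vinylketene may be lost to dimerisation or to acylation of the product phenol before it meets the alkyne, the ynol silyl ether may degrade under short-wavelength light, and the light-absorbing product may stall conversion. The fallback generates the same vinylketene 20 thermally and without light. Cyclobutane-1,3-dione is silylated (TIPSOTf, Et3N, CH2Cl2) to 3-[(triisopropylsilyl)oxy]cyclobut-2-en-1-one F1. Heating F1 with 19 in toluene at 80–110 °C should open the cyclobutenone by four-electron electrocyclic cleavage to 20, which then follows the same [2+2] addition, ring opening and six-electron closure. This fallback sets out from 19 and returns to the route at 23.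

Step 13 (photo-Fries shift). The acetyl/aryloxy radical pair may escape the solvent cage and return phenol 23, recombination may occur at the para carbon, and the product ketone may filter the light and hold conversion low. The fallback installs the C4a carbon by chelation-controlled chemistry instead of a radical shift. Phenol 23 is ortho-formylated (MgCl2, Et3N, paraformaldehyde, MeCN, reflux; Casnati–Skattebøl formylation, specific for the position next to the magnesium phenoxide) to 2-hydroxy-3-[(2R,3R)-4-[(tert-butyldimethylsilyl)oxy]-3-methyl-2-(3-methylbut-2-en-1-yl)butyl]-4,6-bis[(triisopropylsilyl)oxy]benzaldehyde F2. MeMgBr (3 equiv, THF, −78 → 0 °C) then gives the carbinol 1-{2-hydroxy-3-[(2R,3R)-4-[(tert-butyldimethylsilyl)oxy]-3-methyl-2-(3-methylbut-2-en-1-yl)butyl]-4,6-bis[(triisopropylsilyl)oxy]phenyl}ethan-1-ol F3 as a mixture of carbinol epimers, which is oxidised at once with MnO2 in CH2Cl2. This fallback sets out from 23 (step 12 is then not needed) and returns to the route at 25.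

Step 17 (asymmetric conjugate arylation). The electron-rich ortho-methoxy boronic acid may protodeboronate faster than it transmetalates, the electron-rich chromone with its peri silyloxy group may insert slowly, and facial selectivity may be eroded. The fallback builds ring C from a chalcone instead of adding ring B to a chromone. 4-Hydroxy-2-methoxybenzaldehyde is silylated (TIPSCl, imidazole) to 2-methoxy-4-[(triisopropylsilyl)oxy]benzaldehyde F4. Pyrrolidine-mediated Claisen–Schmidt condensation of 25 with F4 (EtOH, 60 °C) gives (E)-1-{2-hydroxy-3-[(2R,3R)-4-[(tert-butyldimethylsilyl)oxy]-3-methyl-2-(3-methylbut-2-en-1-yl)butyl]-4,6-bis[(triisopropylsilyl)oxy]phenyl}-3-{2-methoxy-4-[(triisopropylsilyl)oxy]phenyl}prop-2-en-1-one F5. Under the same conditions F5 closes by oxa-Michael addition of O8a to 33 together with its C2 epimer, (2R)-8-[(2R,3R)-4-[(tert-butyldimethylsilyl)oxy]-3-methyl-2-(3-methylbut-2-en-1-yl)butyl]-2-{2-methoxy-4-[(triisopropylsilyl)oxy]phenyl}-5,7-bis[(triisopropylsilyl)oxy]-2,3-dihydro-4H-chromen-4-one F6. The two epimers are separated by preparative HPLC on a chiral stationary phase, and F6 is returned to the pyrrolidine equilibration. This fallback sets out from 25 and returns to the route at 33.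

**Further compounds**

F1 | step 11 | 3-[(triisopropylsilyl)oxy]cyclobut-2-en-1-one | O=C1C=C(O[Si](C(C)C)(C(C)C)C(C)C)C1
F2 | step 13 | 2-hydroxy-3-[(2R,3R)-4-[(tert-butyldimethylsilyl)oxy]-3-methyl-2-(3-methylbut-2-en-1-yl)butyl]-4,6-bis[(triisopropylsilyl)oxy]benzaldehyde | O=Cc1c(O)c(C[C@@H](CC=C(C)C)[C@@H](C)CO[Si](C)(C)C(C)(C)C)c(O[Si](C(C)C)(C(C)C)C(C)C)cc1O[Si](C(C)C)(C(C)C)C(C)C
F3 | step 13 | 1-{2-hydroxy-3-[(2R,3R)-4-[(tert-butyldimethylsilyl)oxy]-3-methyl-2-(3-methylbut-2-en-1-yl)butyl]-4,6-bis[(triisopropylsilyl)oxy]phenyl}ethan-1-ol | CC(O)c1c(O)c(C[C@@H](CC=C(C)C)[C@@H](C)CO[Si](C)(C)C(C)(C)C)c(O[Si](C(C)C)(C(C)C)C(C)C)cc1O[Si](C(C)C)(C(C)C)C(C)C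
F4 | step 17 | 2-methoxy-4-[(triisopropylsilyl)oxy]benzaldehyde | COc1cc(O[Si](C(C)C)(C(C)C)C(C)C)ccc1C=O
F5 | step 17 | (E)-1-{2-hydroxy-3-[(2R,3R)-4-[(tert-butyldimethylsilyl)oxy]-3-methyl-2-(3-methylbut-2-en-1-yl)butyl]-4,6-bis[(triisopropylsilyl)oxy]phenyl}-3-{2-methoxy-4-[(triisopropylsilyl)oxy]phenyl}prop-2-en-1-one | COc1cc(O[Si](C(C)C)(C(C)C)C(C)C)ccc1/C=C/C(=O)c1c(O)c(C[C@@H](CC=C(C)C)[C@@H](C)CO[Si](C)(C)C(C)(C)C)c(O[Si](C(C)C)(C(C)C)C(C)C)cc1O[Si](C(C)C)(C(C)C)C(C)C
F6 | step 17 | (2R)-8-[(2R,3R)-4-[(tert-butyldimethylsilyl)oxy]-3-methyl-2-(3-methylbut-2-en-1-yl)butyl]-2-{2-methoxy-4-[(triisopropylsilyl)oxy]phenyl}-5,7-bis[(triisopropylsilyl)oxy]-2,3-dihydro-4H-chromen-4-one | COc1cc(O[Si](C(C)C)(C(C)C)C(C)C)ccc1[C@H]1CC(=O)c2c(O[Si](C(C)C)(C(C)C)C(C)C)cc(O[Si](C(C)C)(C(C)C)C(C)C)c(C[C@@H](CC=C(C)C)[C@@H](C)CO[Si](C)(C)C(C)(C)C)c2O1
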